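## Analysis of the target

Target 27 is a labdane: a trans-fused decalin (ring A = C1–C5 and C10 with the gem-dimethyl carbon C4; ring B = C5–C10) whose C9 carries a two-carbon tether (C11, C12) to a 3-hydroxy-γ-butyrolactone (C13 carbinol, C14, C15 carbonyl, C16 CH2O). Ring B holds an axial 6β-hydroxyl, the C7 ketone and the tetrasubstituted C8=C9 enone alkene with the C17 methyl on C8. Three stereocentres are contiguous: quaternary C10 (S), C5 (S, hydrogen trans to C20) and C6 (S, hydroxyl cis to C20 and 1,3-diaxial to C20 and to the β methyl on C4). The fourth, C13 (S), is a tertiary carbinol with three CH2 arms, too far from the ring for any relay, so it needs its own source of chirality. The C6/C7 α-ketol (epimerisation, ketol shift) and the tertiary β-hydroxy lactone (ring opening, retro-aldol, dehydration) are base-sensitive, so the closing steps should be neutral or acidic. The hard points are quaternary C10 beside quaternary C4, the hindered axial C6 hydroxyl, and C5: with a C6 ketone and sp2 carbons at C7–C9, the trans fusion of a 4,4,10-trimethyl decalin cannot be assumed to be the thermodynamic one. The plan rests on ring B: C6 and C9 are para-related and both derive from carbonyls, and C8 and C10 carry the methyls flanking C9. That is the pattern of quinone 1, and C1–C4 with the gem-dimethyl terminus is diene 2.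

## Retrosynthetic reasoning

**27 to 24.** The lactone C16–O bond and the C6 protecting group are opened first. This leads back through silyl ether 26 to acid 24, in which C13–OH and C16–OH are tied as a dioxolane. Forward, acid hydrolysis of the dioxolane lets the C16 hydroxyl close the five-membered lactone, and the silyl group is removed last under non-basic conditions.

**24 to 21.** C15 is taken back to the alcohol level (22) and masked as a benzyl ether, and the C2=C3 alkene left by the cycloaddition is restored (21). One hydrogenation then does both jobs forward, at a stage where the only other alkene, C8=C9, is tetrasubstituted and conjugated.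

**21 to 20.** The enone is disconnected by a 1,3-oxygen transposition to the tertiary allylic alcohol 20 (C9–OH, C7=C8). This is chosen over a direct C9 alkylation because it lets the side chain enter as a nucleophile at a ketone that cannot enolise.

**20 to 7 and 18.** The C9–C11 bond is cut to give enone 7 and the organolithium 19 made from iodide 18. The cut is placed here because it separates the ring stereocentres from C13 completely, so each half carries its own chirality.

**18 to 8.** C13 is traced to (S)-malic acid 8. The carbinol carbon of 8 already bears the hydroxyl, a carboxyl (future C16) and a CH2CO2H arm (future C14–C15). The missing C12–C13 bond is made by allylation of the dioxolanone 9 with retention (11), and the allyl group is later shortened to the C11–C12 iodoethyl arm. Reduction (12), acetonide formation (13) and benzylation (15) differentiate the three oxygens.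

**7 to 5.** The C6–H bond is cut: 7 comes from the allylic alcohol 6, and 6 from hydride addition to the less hindered of the two carbonyls of the trans-fused dione 5. This differentiates C6 from C9 without protecting-group traffic.

**5 to 3.** C5 is inverted through the dienol ether 4. The cycloaddition can only deliver a cis fusion, and C5 is acidic only while C6 is a ketone, so the correction has to be made here. It is planned as a kinetic protonation, not an equilibration.

**3 to 1 and 2.** The C1–C10 and C4–C5 bonds are cut in a [4+2] sense. This removes ring A, both quaternary carbons and the C10 stereocentre in one step and ends at two commercial compounds.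

## Alternatives that were turned down

**Alternative 1:** Rings A and B would both be cut at C5–C10 and C8–C9. Forward, an acyclic trienal A2 would undergo an intramolecular Diels–Alder reaction under chiral secondary-amine (iminium) catalysis to give the trans-fused octalin aldehyde A1.
- For: two rings and four stereocentres form at once, and the trans fusion comes directly. On both points it is stronger than the chosen plan, which closes one ring and has to correct C5 afterwards.
- Against: the dienophile of A2 is a β,β-disubstituted enal that must form quaternary C10, a poor case for iminium activation, and the diene terminus sits beside neopentyl C4. A2 needs a multi-step synthesis with three defined alkene geometries.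
- Against: A1 has no oxygen on ring B. C6–OH, the C7 ketone and the C8=C9 alkene would all have to be introduced, destroying the C8 and C9 stereocentres just made, and the C11 formyl group would have to be reduced and extended.
- In its place the chosen plan takes both ring-B oxygens and the C8 methyl from 1 at the right oxidation level and starts from commercial partners.

**Alternative 2:** Ring B would be cut at C7–C8 and C9–C10. Forward, the ring-A dienyl silyl ether A4 would add to the ynoyl imide A5 under a chiral Lewis acid to give the 1,4-cyclohexadiene A3.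
- For: A3 already has the C8=C9 alkene, the C8 methyl, a carbon substituent on C9 and an enol ether oxygen at C6. Here it is stronger than the chosen plan, which reaches the C9 substituent and the C8=C9 alkene only by addition and transposition.
- Against: A4 is a 2,6,6-trimethylcyclohexenyl diene, twisted out of the s-cis conformation and fully substituted at the terminus that becomes C10. Face selection at such a terminus with an alkynoyl dienophile has no dependable basis.
- Against: C7 arrives as CH2 and needs a later allylic oxidation, the C9 acyl group is at the wrong oxidation level for C11, and C5 still has to be set by protonation of the C5=C6 enol ether. The C5 problem is therefore not avoided.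
- In its place the chosen plan offers a precedented catalyst–quinone pairing, commercial partners and oxygen at both C6 and C9.

**Alternative 3:** Only the C4–C5 bond would be cut. Forward, the enol triflate A7 would undergo a reductive Heck cyclisation: zerovalent palladium inserts, the alkenylpalladium adds 6-exo to the methylidene group, and a hydride donor reduces the neopentylpalladium species to the second C4 methyl, giving A6.
- For: the ring closure and the creation of quaternary C4 are mechanistically safe, since no β-hydrogen is available, and C10 could come from well-established enantioselective chemistry. The key step is clearly less risky than a hindered intermolecular cycloaddition.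
- Against: it forms one bond and one ring on a preformed ring B. A6 lacks the C8 methyl and both ring-B oxygens, carries a C9 silyl ether that must become the attachment point, and has a C5=C6 alkene from which C5 and C6 would still have to be set. A7 itself needs a long preparation.
- In its place the chosen plan forms two skeletal bonds, both quaternary carbons and the complete ring-B functionality in its key step.

Key step: step 1

## Remarks before the steps

- Positions are given in labdane numbering: C1–C10 decalin, C11–C16 side chain, C17 on C8, C18 and C19 on C4, C20 on C10; β is the face of C20.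
- Assumption: the facial sense of the oxazaborolidinium catalyst is taken from the usual pre-transition-state picture (vinylic C–H···O contact of the quinone to the ring oxygen, shielding by the cis phenyl group). This points to the (R)-prolinol-derived catalyst for 10S. The mirror-image catalyst would be used, with nothing else changed, should the adduct prove antipodal.
- The catalyst precursor is made in one operation from commercial (R)-α,α-diphenyl-2-pyrrolidinemethanol and 2-methylphenylboronic acid and is activated in the flask.
- Compound 20 is carried as both C9 epimers, which converge in step 13.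

## Route

Step 1
Reactants: 1 2,6-dimethyl-1,4-benzoquinone; 2 4-methylpenta-1,3-diene
Product: 3 (4aR,8aS)-2,5,5,8a-tetramethyl-4a,5,8,8a-tetrahydronaphthalene-1,4-dione (cis-fused adduct; labdane 5R,10S)
Conditions: (R)-tetrahydro-1-(2-methylphenyl)-3,3-diphenyl-1H,3H-pyrrolo[1,2-c][1,3,2]oxazaborole (20 mol %), HN(SO2CF3)2 (20 mol %), 2 (5 equiv), CH2Cl2, −78 → −30 °C
Reagents that add atoms: none
Why: Protonation of the oxazaborolidine nitrogen gives a cationic boron Lewis acid that binds the quinone at the C6 carbonyl, the only one flanked by vinylic C–H bonds, so the methyl-bearing carbon (future C10) becomes the electrophilic β-position. The diene attacks it with its unsubstituted terminus C1, the end whose reaction leaves a dimethyl-stabilised allyl cation, and the C4–C5 bond follows in the same encounter, so the event is a strongly asynchronous Diels–Alder reaction. Ring A is closed as a six-membered ring by suprafacial [4+2] addition across C5=C10; in the stepwise limit the boron enolate carbon C5 closes onto the allyl cation terminus C4. The closest known reaction type is the enantioselective Diels–Alder reaction of dialkyl-1,4-benzoquinones under protonated oxazaborolidine catalysis, including cases that form a quaternary carbon at a methylated quinone carbon; Lewis-acid-promoted additions of this diene to enones show the same orientation. C10 is set by the catalyst, which covers one quinone face with the phenyl group cis to the bound carbonyl and leaves the other open to the diene. C5 is set relative to C10 by the suprafacial closure, hence the cis fusion, and endo versus exo is irrelevant because neither diene terminus is stereogenic. Regiochemistry is needed and is secured by the carbonyl choice of the Lewis acid and the polarisation of the diene, while the two methylated quinone alkenes are equivalent by symmetry and quaternary C10 blocks aromatisation. The weak point is the small s-cis population of a diene with a cis terminal methyl, which is why the diene is used in excess at low temperature.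

Step 2
Reactants: 3 (4aR,8aS)-2,5,5,8a-tetramethyl-4a,5,8,8a-tetrahydronaphthalene-1,4-dione
Product: 5 (4aS,8aS)-2,5,5,8a-tetramethyl-4a,5,8,8a-tetrahydronaphthalene-1,4-dione (trans-fused dione), via trimethylsilyl dienol ether 4 (not isolated)
Conditions: Me3SiOSO2CF3, Et3N, CH2Cl2, 0 °C; evaporate; then Bu4NF, AcOH, THF, −78 °C
Reagents that add atoms: none
Why: Soft enolisation can only involve the C6 carbonyl (C9 has no enolisable position) and should give the linearly conjugated C5=C6 dienol ether 4; fluoride then frees the enolate, which acetic acid protonates at −78 °C on the α face of C5, anti to the axial C20 methyl and the β methyl on C4 that flank the β face, so the trans fusion arises by kinetic enolate protonation. Equilibration with base is avoided on purpose, because in this 4,4,10-trimethyl series with sp2 carbons at C7–C9 the cis dione may well be the more stable epimer.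

Step 3
Reactants: 5 (4aS,8aS)-2,5,5,8a-tetramethyl-4a,5,8,8a-tetrahydronaphthalene-1,4-dione
Product: 6 (4R,4aS,8aS)-4-hydroxy-2,5,5,8a-tetramethyl-4a,5,8,8a-tetrahydronaphthalen-1(4H)-one (6β-hydroxy-2,7-dien-9-one)
Conditions: NaBH4, CeCl3·7H2O, MeOH, −78 °C
Reagents that add atoms: none
Why: Luche 1,2-reduction; the C9 carbonyl sits between quaternary C10 and the methylated C8 and should be the slower one, the same bias by which 2,6,6-trimethylcyclohex-2-ene-1,4-dione is reduced at its unhindered carbonyl. Hydride enters C6 from the α face because C20 and the β methyl on C4 cover the β face, which gives the axial 6β-alcohol; the low temperature keeps C5 from epimerising before reduction.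

Step 4
Reactants: 6 (4R,4aS,8aS)-4-hydroxy-2,5,5,8a-tetramethyl-4a,5,8,8a-tetrahydronaphthalen-1(4H)-one
Product: 7 (4R,4aS,8aS)-4-(tert-butyldimethylsilyloxy)-2,5,5,8a-tetramethyl-4a,5,8,8a-tetrahydronaphthalen-1(4H)-one
Conditions: t-BuMe2SiOSO2CF3, 2,6-lutidine, CH2Cl2, 0 °C → rt
Reagents that add atoms: tert-butyldimethylsilyl trifluoromethanesulfonate, CC(C)(C)[Si](C)(C)OS(=O)(=O)C(F)(F)F
Why: Silylation with the triflate, the reagent of choice for a hindered axial secondary alcohol; the ether must survive an organolithium, a chromium oxidant and hydrogenation and must keep the allylic C6 alcohol from being oxidised in step 13.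

Step 5
Reactants: 8 (S)-malic acid
Product: 9 [(2S,4S)-2-tert-butyl-5-oxo-1,3-dioxolan-4-yl]acetic acid
Conditions: t-BuCHO, TsOH (cat.), H2SO4 (cat.), pentane, reflux with water separator; recrystallisation
Reagents that add atoms: 2,2-dimethylpropanal, CC(C)(C)C=O
Why: Acetalisation of the α-hydroxy acid to the cis-dioxolanone, which is purified by crystallisation; the new acetal centre stores the chirality of 8 for the next step (self-regeneration of a stereocentre).

Step 6
Reactants: 9 [(2S,4S)-2-tert-butyl-5-oxo-1,3-dioxolan-4-yl]acetic acid
Product: 11 [(2S,4S)-2-tert-butyl-5-oxo-4-(prop-2-en-1-yl)-1,3-dioxolan-4-yl]acetic acid, via dilithium enolate carboxylate 10 (not isolated)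
Conditions: LiN(SiMe3)2 (2.2 equiv), THF, −78 °C; then allyl bromide, −78 → −30 °C; aq. HCl work-up
Reagents that add atoms: allyl bromide, C=CCBr
Why: Enolate alkylation of the dioxolanone; the electrophile enters trans to the tert-butyl group, so allyl takes the place of the former hydrogen with overall retention and fixes the C13 configuration (allyl = future C12–C11, CH2CO2H = C14–C15, ring carbonyl = C16).

Step 7
Reactants: 11 [(2S,4S)-2-tert-butyl-5-oxo-4-(prop-2-en-1-yl)-1,3-dioxolan-4-yl]acetic acid
Product: 12 (2S)-2-(prop-2-en-1-yl)butane-1,2,4-triol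
Conditions: LiAlH4, THF, 0 °C → reflux; aqueous NaOH work-up
Reagents that add atoms: none
Why: Hydride reduction of the acid and of the acylal-type lactone carbonyl; the pivaldehyde unit leaves as its alcohol and the quaternary carbinol is untouched.

Step 8
Reactants: 12 (2S)-2-(prop-2-en-1-yl)butane-1,2,4-triol
Product: 13 2-[(4S)-2,2-dimethyl-4-(prop-2-en-1-yl)-1,3-dioxolan-4-yl]ethan-1-ol
Conditions: Me2C(OMe)2, TsOH (cat.), acetone, rt
Reagents that add atoms: 2,2-dimethoxypropane, COC(C)(C)OC
Why: Thermodynamic acetonide formation; the five-membered 1,2-acetal is favoured over the six-membered 1,3-acetal, which would place a substituent of the quaternary carbon syn-axial to an acetal methyl, so the C15 hydroxyl is left free.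

Step 9
Reactants: 13 2-[(4S)-2,2-dimethyl-4-(prop-2-en-1-yl)-1,3-dioxolan-4-yl]ethan-1-ol
Product: 15 (4S)-4-[2-(benzyloxy)ethyl]-2,2-dimethyl-4-(prop-2-en-1-yl)-1,3-dioxolane, via sodium alkoxide 14 (not isolated)
Conditions: NaH, THF/DMF, 0 °C; then BnBr, Bu4NI (cat.), rt
Reagents that add atoms: benzyl bromide, BrCc1ccccc1
Why: Williamson ether synthesis on an unhindered primary alkoxide; the benzyl ether masks C15 through the organolithium and chromium steps and is removed in the hydrogenation of step 14.

Step 10
Reactants: 15 (4S)-4-[2-(benzyloxy)ethyl]-2,2-dimethyl-4-(prop-2-en-1-yl)-1,3-dioxolane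
Product: 17 2-{(4S)-4-[2-(benzyloxy)ethyl]-2,2-dimethyl-1,3-dioxolan-4-yl}ethan-1-ol, via ozonide 16 (not isolated)
Conditions: O3, CH2Cl2, −78 °C (indicator end point); then NaBH4, MeOH, −78 °C → rt
Reagents that add atoms: ozone, [O-][O+]=O
Why: Ozonolysis with reductive work-up cuts the allyl group down to the two-carbon hydroxyethyl arm (C12–C11); the terminal alkene is far more reactive towards ozone than the benzyl ether if the addition is stopped at the end point.

Step 11
Reactants: 17 2-{(4S)-4-[2-(benzyloxy)ethyl]-2,2-dimethyl-1,3-dioxolan-4-yl}ethan-1-ol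
Product: 18 (4R)-4-[2-(benzyloxy)ethyl]-4-(2-iodoethyl)-2,2-dimethyl-1,3-dioxolane
Conditions: I2, PPh3, imidazole, CH2Cl2, 0 °C → rt
Reagents that add atoms: iodine, II
Why: Appel-type iodination of a primary alcohol under buffered conditions that spare the acetonide; the descriptor changes to R only because iodine raises the priority of its arm.

Step 12
Reactants: 18 (4R)-4-[2-(benzyloxy)ethyl]-4-(2-iodoethyl)-2,2-dimethyl-1,3-dioxolane; 7 (4R,4aS,8aS)-4-(tert-butyldimethylsilyloxy)-2,5,5,8a-tetramethyl-4a,5,8,8a-tetrahydronaphthalen-1(4H)-one
Product: 20 15-benzyloxy-6β-(tert-butyldimethylsilyloxy)-13,16-(isopropylidenedioxy)labda-2,7-dien-9-ol (5S,6R,10S,13S; both C9 epimers), via alkyllithium 19 (not isolated)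
Conditions: t-BuLi (2.1 equiv per 18), Et2O/pentane, −78 °C; then 7, −78 → −40 °C; aq. NH4Cl
Reagents that add atoms: none
Why: Iodine–lithium exchange gives a primary alkyllithium whose γ-alkoxy group is a poor leaving group at −78 °C, and it adds 1,2 to the C9 carbonyl, which has no α-hydrogen and is of the 2,6,6-trisubstituted cyclohexenone type known to accept organolithiums. The C9 configuration is irrelevant because it is erased in step 13.

Step 13
Reactants: 20 15-benzyloxy-6β-(tert-butyldimethylsilyloxy)-13,16-(isopropylidenedioxy)labda-2,7-dien-9-ol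
Product: 21 15-benzyloxy-6β-(tert-butyldimethylsilyloxy)-13,16-(isopropylidenedioxy)labda-2,8-dien-7-one (5S,6S,10S,13S)
Conditions: (C5H5NH)[CrO3Cl] (pyridinium chlorochromate, 3 equiv), 4 Å molecular sieves, CH2Cl2, rt
Reagents that add atoms: pyridinium chlorochromate, [O-][Cr](=O)(=O)Cl.c1cc[nH+]cc1
Why: Dauben–Babler oxidative transposition: the chromate ester of the tertiary allylic alcohol shifts [3,3] to C7 and is oxidised there, which gives the C7 ketone and the tetrasubstituted C8=C9 alkene from either C9 epimer. The silyl ether keeps C6 from being oxidised.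

Step 14
Reactants: 21 15-benzyloxy-6β-(tert-butyldimethylsilyloxy)-13,16-(isopropylidenedioxy)labda-2,8-dien-7-one
Product: 22 6β-(tert-butyldimethylsilyloxy)-15-hydroxy-13,16-(isopropylidenedioxy)labd-8-en-7-one (5S,6S,10S,13S)
Conditions: H2 (1 atm), 10% Pd/C, EtOAc, rt
Reagents that add atoms: none
Why: Heterogeneous hydrogenation saturates the cis-disubstituted C2=C3 alkene and hydrogenolyses the benzyl ether in one operation; the tetrasubstituted, conjugated and doubly flanked C8=C9 alkene should not react at 1 atm, and no stereocentre is formed.

Step 15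
Reactants: 22 6β-(tert-butyldimethylsilyloxy)-15-hydroxy-13,16-(isopropylidenedioxy)labd-8-en-7-one
Product: 24 6β-(tert-butyldimethylsilyloxy)-13,16-(isopropylidenedioxy)-7-oxolabd-8-en-15-oic acid (5S,6S,10S,13S), via aldehyde 23 (not isolated)
Conditions: TEMPO (0.2 equiv), PhI(OAc)2 (2.5 equiv), MeCN/H2O (1:1), rt
Reagents that add atoms: water, O
Why: Oxoammonium oxidation of the only free hydroxyl through the aldehyde hydrate to the acid; the medium is non-basic, so the silyl ether, the dioxolane and the C6 centre next to the ketone are not at risk.

Step 16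
Reactants: 24 6β-(tert-butyldimethylsilyloxy)-13,16-(isopropylidenedioxy)-7-oxolabd-8-en-15-oic acid
Product: 26 6β-(tert-butyldimethylsilyloxy)-13-hydroxy-7-oxolabd-8-en-15,16-olide (5S,6S,10S,13S), via dihydroxy acid 25 (not isolated)
Conditions: 1 M aq. HCl, THF, rt
Reagents that add atoms: none
Why: Acid hydrolysis of the dioxolane frees the C13 and C16 hydroxyls, and the primary C16 hydroxyl closes onto the C15 acid by 5-exo-trig lactonisation; the tertiary C13 hydroxyl could only give a β-lactone and stays free.

Step 17
Reactants: 26 6β-(tert-butyldimethylsilyloxy)-13-hydroxy-7-oxolabd-8-en-15,16-olide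
Product: 27 (5S,6S,10S,13S)-6β,13-dihydroxy-7-oxolabd-8-en-15,16-olide (CNP0324736.2)
Conditions: HF·pyridine, pyridine, THF, 0 °C → rt
Reagents that add atoms: none
Why: Fluoride-assisted desilylation, which does not depend on access to the crowded carbinol carbon; the acidic, non-basic medium avoids epimerisation of C6 in the α-ketol and opening of the β-hydroxy lactone.

## Compound list

1 | 2,6-dimethyl-1,4-benzoquinone | CC1=CC(=O)C=C(C)C1=O | starting material
2 | 4-methylpenta-1,3-diene | C=CC=C(C)C | starting material
3 | (4aR,8aS)-2,5,5,8a-tetramethyl-4a,5,8,8a-tetrahydronaphthalene-1,4-dione (cis-fused) | CC1=CC(=O)[C@@H]2C(C)(C)C=CC[C@]2(C)C1=O | intermediate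
4 | (8aS)-2,5,5,8a-tetramethyl-4-(trimethylsilyloxy)-8,8a-dihydronaphthalen-1(5H)-one | CC1=CC(O[Si](C)(C)C)=C2C(C)(C)C=CC[C@]2(C)C1=O | intermediate
5 | (4aS,8aS)-2,5,5,8a-tetramethyl-4a,5,8,8a-tetrahydronaphthalene-1,4-dione (trans-fused) | CC1=CC(=O)[C@H]2C(C)(C)C=CC[C@]2(C)C1=O | intermediate
6 | (4R,4aS,8aS)-4-hydroxy-2,5,5,8a-tetramethyl-4a,5,8,8a-tetrahydronaphthalen-1(4H)-one | CC1=C[C@@H](O)[C@H]2C(C)(C)C=CC[C@]2(C)C1=O | intermediate
7 | (4R,4aS,8aS)-4-(tert-butyldimethylsilyloxy)-2,5,5,8a-tetramethyl-4a,5,8,8a-tetrahydronaphthalen-1(4H)-one | CC1=C[C@@H](O[Si](C)(C)C(C)(C)C)[C@H]2C(C)(C)C=CC[C@]2(C)C1=O | intermediate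
8 | (S)-malic acid | OC(=O)C[C@H](O)C(=O)O | starting material
9 | [(2S,4S)-2-tert-butyl-5-oxo-1,3-dioxolan-4-yl]acetic acid | OC(=O)C[C@@H]1O[C@H](C(C)(C)C)OC1=O | intermediate
10 | dilithium enolate carboxylate of 9 | [Li+].[Li+].[O-]C(=O)CC1=C([O-])O[C@@H](C(C)(C)C)O1 | intermediate
11 | [(2S,4S)-2-tert-butyl-5-oxo-4-(prop-2-en-1-yl)-1,3-dioxolan-4-yl]acetic acid | OC(=O)C[C@]1(CC=C)O[C@H](C(C)(C)C)OC1=O | intermediate
12 | (2S)-2-(prop-2-en-1-yl)butane-1,2,4-triol | OCC[C@](CO)(CC=C)O | intermediate
13 | 2-[(4S)-2,2-dimethyl-4-(prop-2-en-1-yl)-1,3-dioxolan-4-yl]ethan-1-ol | OCC[C@@]1(CC=C)COC(C)(C)O1 | intermediate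
14 | sodium alkoxide of 13 | [Na+].[O-]CC[C@@]1(CC=C)COC(C)(C)O1 | intermediate
15 | (4S)-4-[2-(benzyloxy)ethyl]-2,2-dimethyl-4-(prop-2-en-1-yl)-1,3-dioxolane | c1ccccc1COCC[C@@]2(CC=C)COC(C)(C)O2 | intermediate
16 | ozonide of 15 (3-substituted 1,2,4-trioxolane, mixture at the trioxolane carbon) | c1ccccc1COCC[C@@]2(CC3OCOO3)COC(C)(C)O2 | intermediate
17 | 2-{(4S)-4-[2-(benzyloxy)ethyl]-2,2-dimethyl-1,3-dioxolan-4-yl}ethan-1-ol | c1ccccc1COCC[C@@]2(CCO)COC(C)(C)O2 | intermediate
18 | (4R)-4-[2-(benzyloxy)ethyl]-4-(2-iodoethyl)-2,2-dimethyl-1,3-dioxolane | c1ccccc1COCC[C@@]2(CCI)COC(C)(C)O2 | intermediate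
19 | alkyllithium from 18 (lithium in place of iodine) | c1ccccc1COCC[C@@]2(CC[Li])COC(C)(C)O2 | intermediate
20 | 15-benzyloxy-6β-(tert-butyldimethylsilyloxy)-13,16-(isopropylidenedioxy)labda-2,7-dien-9-ol (5S,6R,10S,13S; C9 epimers) | CC1=C[C@@H](O[Si](C)(C)C(C)(C)C)[C@H]2C(C)(C)C=CC[C@]2(C)C1(O)CC[C@]3(CCOCc4ccccc4)COC(C)(C)O3 | intermediate
21 | 15-benzyloxy-6β-(tert-butyldimethylsilyloxy)-13,16-(isopropylidenedioxy)labda-2,8-dien-7-one (5S,6S,10S,13S) | CC1=C(CC[C@]3(CCOCc4ccccc4)COC(C)(C)O3)[C@@]2(C)CC=CC(C)(C)[C@@H]2[C@H](O[Si](C)(C)C(C)(C)C)C1=O | intermediate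
22 | 6β-(tert-butyldimethylsilyloxy)-15-hydroxy-13,16-(isopropylidenedioxy)labd-8-en-7-one (5S,6S,10S,13S) | CC1=C(CC[C@]3(CCO)COC(C)(C)O3)[C@@]2(C)CCCC(C)(C)[C@@H]2[C@H](O[Si](C)(C)C(C)(C)C)C1=O | intermediate
23 | 6β-(tert-butyldimethylsilyloxy)-13,16-(isopropylidenedioxy)-7-oxolabd-8-en-15-al | CC1=C(CC[C@]3(CC=O)COC(C)(C)O3)[C@@]2(C)CCCC(C)(C)[C@@H]2[C@H](O[Si](C)(C)C(C)(C)C)C1=O | intermediate
24 | 6β-(tert-butyldimethylsilyloxy)-13,16-(isopropylidenedioxy)-7-oxolabd-8-en-15-oic acid (5S,6S,10S,13S) | CC1=C(CC[C@]3(CC(=O)O)COC(C)(C)O3)[C@@]2(C)CCCC(C)(C)[C@@H]2[C@H](O[Si](C)(C)C(C)(C)C)C1=O | intermediate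
25 | 6β-(tert-butyldimethylsilyloxy)-13,16-dihydroxy-7-oxolabd-8-en-15-oic acid | CC1=C(CC[C@@](O)(CO)CC(=O)O)[C@@]2(C)CCCC(C)(C)[C@@H]2[C@H](O[Si](C)(C)C(C)(C)C)C1=O | intermediate
26 | 6β-(tert-butyldimethylsilyloxy)-13-hydroxy-7-oxolabd-8-en-15,16-olide (5S,6S,10S,13S) | CC1=C(CC[C@@]3(O)COC(=O)C3)[C@@]2(C)CCCC(C)(C)[C@@H]2[C@H](O[Si](C)(C)C(C)(C)C)C1=O | intermediate
27 | (5S,6S,10S,13S)-6β,13-dihydroxy-7-oxolabd-8-en-15,16-olide (CNP0324736.2) | CC1=C(CC[C@@]2(O)COC(=O)C2)[C@@]2(C)CCCC(C)(C)[C@@H]2[C@H](O)C1=O | target

## Step count and the least certain steps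

Total step count: 17. Longest linear sequence: 13 steps (8 to 18 in steps 5–11, then steps 12–17). The ring branch from 1 and 2 is 10 steps long.

**Step 1 (key step).** The diene may turn over too slowly because its s-cis conformer is barely populated. The zwitterion-like intermediate of the asynchronous addition may be diverted to [2+2] or ene-type products. The acid catalyst may isomerise or oligomerise the diene, and the facial discrimination may be insufficient. Fallback: setting out from 1 and 2, the cycloaddition is run with stoichiometric BF3·OEt2 in CH2Cl2, which coordinates the same carbonyl and should give the same constitution as a racemate. The racemate consists of 3 and its mirror image (4aS,8aR)-2,5,5,8a-tetramethyl-4a,5,8,8a-tetrahydronaphthalene-1,4-dione F1, and the two are separated by preparative chromatography on a chiral stationary phase. Compound 3 rejoins the route at step 2, so absolute control then comes from resolution instead of catalysis.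

**Step 2.** Enolisation may take place toward the C8 methyl instead of C5. Protonation may occur on the β face, or the product may re-enolise and drift back to the cis epimer during work-up. Fallback: setting out from 3, the two epimers are equilibrated with DBU in CH2Cl2, 5 is separated by chromatography and recovered 3 is resubmitted. This relies on the thermodynamic ratio plus recycling instead of on kinetic face selection, makes no new compound and returns at 5.

**Step 3.** Hydride may be delivered to the C9 carbonyl as well, or C5 may epimerise before reduction, because the gem-dimethyl group also crowds C6. Fallback: setting out from 3, the C6 carbonyl is masked first.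
- Silylation with t-BuMe2SiOSO2CF3 and Et3N gives the robust dienol ether (8aS)-4-(tert-butyldimethylsilyloxy)-2,5,5,8a-tetramethyl-8,8a-dihydronaphthalen-1(5H)-one F2.
- Alkyllithium 19 is added to its only free carbonyl, C9, to give the tertiary alcohol F3.
- Bu4NF and AcOH at −78 °C unmask C6 with kinetic protonation of C5 and give the 9-hydroxy-7-en-6-one F4.
- Luche reduction of the now unique ketone gives the 6β,9-diol F5.
- Selective silylation of the secondary hydroxyl with one equivalent of the silyl triflate returns to the route at 20.

**Step 13.** The tertiary allylic chromate may ionise and dehydrate to dienes instead of rearranging. The [3,3] shift to C7 may be slow next to the bulky C6 silyl ether, which would leave room for cleavage of the acid-sensitive groups. Fallback: setting out from 20, the hydroxyl is first transposed without oxidation by catalytic Re2O7 in Et2O, the equilibrium being drawn to the tetrasubstituted alkene, to give the secondary allylic alcohol 15-benzyloxy-6β-(tert-butyldimethylsilyloxy)-13,16-(isopropylidenedioxy)labda-2,8-dien-7-ol F6. This is then oxidised with the periodinane 1,1,1-triacetoxy-1,1-dihydro-1,2-benziodoxol-3(1H)-one and returns to the route at 21.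

## Further compounds

F1 | step 1 | (4aS,8aR)-2,5,5,8a-tetramethyl-4a,5,8,8a-tetrahydronaphthalene-1,4-dione (enantiomer of 3) | CC1=CC(=O)[C@H]2C(C)(C)C=CC[C@@]2(C)C1=O
F0 | step 2 | none | none
F2 | step 3 | (8aS)-4-(tert-butyldimethylsilyloxy)-2,5,5,8a-tetramethyl-8,8a-dihydronaphthalen-1(5H)-one | CC1=CC(O[Si](C)(C)C(C)(C)C)=C2C(C)(C)C=CC[C@]2(C)C1=O
F3 | step 3 | 15-benzyloxy-6-(tert-butyldimethylsilyloxy)-13,16-(isopropylidenedioxy)labda-2,5,7-trien-9-ol (C9 epimers) | CC1=CC(O[Si](C)(C)C(C)(C)C)=C2C(C)(C)C=CC[C@]2(C)C1(O)CC[C@]3(CCOCc4ccccc4)COC(C)(C)O3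
F4 | step 3 | 15-benzyloxy-9-hydroxy-13,16-(isopropylidenedioxy)labda-2,7-dien-6-one (trans-fused, C9 epimers) | CC1=CC(=O)[C@H]2C(C)(C)C=CC[C@]2(C)C1(O)CC[C@]3(CCOCc4ccccc4)COC(C)(C)O3
F5 | step 3 | 15-benzyloxy-13,16-(isopropylidenedioxy)labda-2,7-diene-6β,9-diol (C9 epimers) | CC1=C[C@@H](O)[C@H]2C(C)(C)C=CC[C@]2(C)C1(O)CC[C@]3(CCOCc4ccccc4)COC(C)(C)O3
F6 | step 13 | 15-benzyloxy-6β-(tert-butyldimethylsilyloxy)-13,16-(isopropylidenedioxy)labda-2,8-dien-7-ol (C7 epimers) | CC1=C(CC[C@]3(CCOCc4ccccc4)COC(C)(C)O3)[C@@]2(C)CC=CC(C)(C)[C@@H]2[C@H](O[Si](C)(C)C(C)(C)C)C1O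
A1 | alternative 1 | trans-fused drim-6-en-11-al (2,5,5,8a-tetramethyl-1,2,4a,5,6,7,8,8a-octahydronaphthalene-1-carbaldehyde) | C[C@@H]1[C@H](C=O)[C@@]2(C)CCCC(C)(C)[C@@H]2C=C1
A2 | alternative 1 | (2E,8E,10E)-3,7,7-trimethyldodeca-2,8,10-trienal | C/C=C/C=C/C(C)(C)CCC/C(C)=C/C=O
A3 | alternative 2 | 3-{[6-(tert-butyldimethylsilyloxy)-8,10-dimethyl ring-B 1,4-diene]-9-carbonyl}-1,3-oxazolidin-2-one (bicyclic cycloadduct, quaternary C10) | CC1=C(C(=O)N3CCOC3=O)[C@@]2(C)CCCC(C)(C)C2=C(O[Si](C)(C)C(C)(C)C)C1
A4 | alternative 2 | tert-butyldimethyl{[1-(2,6,6-trimethylcyclohex-1-en-1-yl)ethenyl]oxy}silane | C=C(O[Si](C)(C)C(C)(C)C)C1=C(C)CCCC1(C)C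
A5 | alternative 2 | 3-(but-2-ynoyl)-1,3-oxazolidin-2-one | CC#CC(=O)N1CCOC1=O
A6 | alternative 3 | 4,4,10-trimethyloctal-5-en-9-yl tert-butyldimethylsilyl ether (labdane numbering) | CC1(C)CCC[C@]2(C)[C@@H](O[Si](C)(C)C(C)(C)C)CCC=C12
A7 | alternative 3 | 5-(tert-butyldimethylsilyloxy)-6-methyl-6-(4-methylpent-4-en-1-yl)cyclohex-1-en-1-yl trifluoromethanesulfonate | C=C(C)CCC[C@]1(C)[C@@H](O[Si](C)(C)C(C)(C)C)CCC=C1OS(=O)(=O)C(F)(F)F
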